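**Plan**

- Retrosynthesis: the tetrahydrofuran is traced back to a γ-lactone (C5 at the carboxyl level), and the C4–benzyl bond is cut through an α-benzylidene lactone to 3,4,5-trimethoxybenzaldehyde. The lactone is then cut at O1–C2 and at C3–CH2OH in a single Prins disconnection to an (E)-styrylacetic acid and formaldehyde; the alkene is a Wittig bond.
- Enabling feature: with the ring numbered O1, C2 (aryl), C3 (CH2OH), C4 (benzyl), C5, the oxygen O1 on benzylic C2 and the hydroxymethyl on C3 form the 1,3-dioxygen pattern of a styrene–formaldehyde Prins adduct. C5, reached from C3 through C4, can be a carboxyl carbon that delivers O1 internally.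
- Forward: Wittig olefination, then asymmetric Prins lactonisation (the only ring-forming event; this lactone ring becomes the tetrahydrofuran), O-silylation, aldol/dehydration with the same aldehyde, hydrogenation, lactone-to-ether reduction, desilylation.
- Stereochemistry: C3 comes from the chiral acid (alkene face), C2 from anti addition across the (E)-alkene (trans to C3), and C4 from hydrogen delivery anti to the C3 substituent (benzyl cis to CH2OH).

Key step: step 2

Assumption: the sense of induction of the chiral acid in step 2 cannot be predicted with confidence, so the catalyst enantiomer that gives the (4R,5S) lactone is taken to be identified in a trial run (both enantiomers derive from the two BINOL antipodes).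

**Route**

Step 1
Reactants: 1 3,4,5-trimethoxybenzaldehyde; 2 (2-carboxyethyl)triphenylphosphonium bromide
Product: 4 (E)-4-(3,4,5-trimethoxyphenyl)but-3-enoic acid, via sodium carboxylate ylide 3 (not isolated)
Conditions: 2, NaN(SiMe3)2 (2.2 equiv), THF, −78 → 0 °C; then 1, −78 °C → rt; aq. HCl; recrystallisation
Reagents that add atoms: none
Why: Wittig olefination of a non-enolisable aryl aldehyde with the preformed carboxylate ylide is a standard route to 4-arylbut-3-enoic acids and is expected to favour the (E)-alkene, any (Z)-isomer being removed when the crystalline acid is recrystallised.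

Step 2
Reactants: 4 (E)-4-(3,4,5-trimethoxyphenyl)but-3-enoic acid; 5 formaldehyde (charged as paraformaldehyde)
Product: 6 (4R,5S)-4-(hydroxymethyl)-5-(3,4,5-trimethoxyphenyl)dihydrofuran-2(3H)-one
Conditions: (CH2O)n (2–3 equiv), confined BINOL-derived imidodiphosphorimidate (IDPi) Brønsted acid (2–5 mol %), CHCl3, −20 °C → rt; aq. NaHCO3 work-up
Reagents that add atoms: none
Why: Proposed new method: the confined acid protonates and ion-pairs with formaldehyde, the alkene carbon remote from the aryl ring attacks it (C3–CH2OH bond), and the positive charge building at the benzylic carbon, stabilised by the para-methoxy group, is captured by the carboxyl oxygen (O1–C2 bond), after which loss of the carboxyl proton returns the catalyst. The closest known reactions are the achiral acid-promoted Prins lactonisation of β,γ-unsaturated acids with formaldehyde and the IDPi-catalysed asymmetric Prins reaction of styrenes with paraformaldehyde that ends in 1,3-dioxanes; the new element is interception of the chiral ion pair by an internal carboxyl group. The γ-lactone closes by oxygen attack at the benzylic carbon, a closure that is 5-endo with respect to the original alkene, as in halolactonisations of styrylacetic acids, and is feasible because it is in effect capture of a benzylic cation. The CH2OH-bearing centre is set by the alkene face that the chiral counter-anion exposes to formaldehyde, and the aryl-bearing centre follows from anti addition across the (E)-alkene, backed by the thermodynamic preference for the trans lactone should the benzylic C–O bond ionise reversibly. The step needs C–C bond formation at the non-benzylic alkene carbon (secured by the electron-rich aryl group), lactone closure ahead of capture by a second formaldehyde (secured by the five-membered proximity of the carboxyl group) and alkene rather than arene attack (the free ring positions are flanked by substituents and the acid pocket is confined).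

Step 3
Reactants: 6 (4R,5S)-4-(hydroxymethyl)-5-(3,4,5-trimethoxyphenyl)dihydrofuran-2(3H)-one
Product: 7 (4R,5S)-4-{[(tert-butyldiphenylsilyl)oxy]methyl}-5-(3,4,5-trimethoxyphenyl)dihydrofuran-2(3H)-one
Conditions: TBDPSCl, imidazole, DMF, 0 °C → rt
Reagents that add atoms: tert-butyl(chloro)diphenylsilane (TBDPSCl), CC(C)(C)[Si](Cl)(c1ccccc1)c1ccccc1
Why: Standard silylation of a primary alcohol gives a bulky ether that tolerates the enolate, hydride and BF3 steps and later shields one face of the lactone in the hydrogenation.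

Step 4
Reactants: 7 (4R,5S)-4-{[(tert-butyldiphenylsilyl)oxy]methyl}-5-(3,4,5-trimethoxyphenyl)dihydrofuran-2(3H)-one; 1 3,4,5-trimethoxybenzaldehyde
Product: 9 (4R,5S)-4-{[(tert-butyldiphenylsilyl)oxy]methyl}-3-[hydroxy(3,4,5-trimethoxyphenyl)methyl]-5-(3,4,5-trimethoxyphenyl)dihydrofuran-2(3H)-one, via lithium enolate 8 (not isolated)
Conditions: LiN(SiMe3)2 (1.1 equiv), THF, −78 °C; then 1, −78 °C; AcOH quench
Reagents that add atoms: none
Why: Directed aldol addition of a lithium lactone enolate to a non-enolisable aldehyde is the usual way to attach the benzylic carbon in lignan lactone synthesis; the two new centres (C3 and the carbinol carbon, obtained as a diastereomer mixture) are erased in step 5, and C4 and C5 carry no acidic hydrogen under these conditions.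

Step 5
Reactants: 9 (4R,5S)-4-{[(tert-butyldiphenylsilyl)oxy]methyl}-3-[hydroxy(3,4,5-trimethoxyphenyl)methyl]-5-(3,4,5-trimethoxyphenyl)dihydrofuran-2(3H)-one
Product: 11 (3E,4R,5S)-4-{[(tert-butyldiphenylsilyl)oxy]methyl}-3-(3,4,5-trimethoxybenzylidene)-5-(3,4,5-trimethoxyphenyl)dihydrofuran-2(3H)-one, via mesylate 10 (not isolated)
Conditions: MsCl, Et3N, CH2Cl2, 0 °C; then DBU, 0 °C → rt
Reagents that add atoms: none
Why: Mesylation followed by E1cB elimination is a routine dehydration of lactone aldols to the conjugated (E)-benzylidene lactone; the alkene geometry is thermodynamic and is not carried into the target, and short exposure to DBU at or below room temperature should avoid migration of the double bond into the ring.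

Step 6
Reactants: 11 (3E,4R,5S)-4-{[(tert-butyldiphenylsilyl)oxy]methyl}-3-(3,4,5-trimethoxybenzylidene)-5-(3,4,5-trimethoxyphenyl)dihydrofuran-2(3H)-one
Product: 12 (3R,4R,5S)-4-{[(tert-butyldiphenylsilyl)oxy]methyl}-3-(3,4,5-trimethoxybenzyl)-5-(3,4,5-trimethoxyphenyl)dihydrofuran-2(3H)-one
Conditions: H2 (1 atm), Pd/C (10 wt %), EtOAc, rt, stopped after one equivalent of H2
Reagents that add atoms: none
Why: Heterogeneous hydrogenation of the exocyclic alkene should deliver hydrogen to C3 from the face opposite the adjacent silyloxymethyl group (held pseudoaxial by allylic 1,3-strain with the benzylidene aryl), placing the benzyl group cis to CH2OSi (3R) as is usual for α-benzylidene β-substituted butyrolactones, while neutral solvent and low pressure should spare the benzylic lactone C–O bond.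

Step 7
Reactants: 12 (3R,4R,5S)-4-{[(tert-butyldiphenylsilyl)oxy]methyl}-3-(3,4,5-trimethoxybenzyl)-5-(3,4,5-trimethoxyphenyl)dihydrofuran-2(3H)-one
Product: 13 (3R,4R,5S)-4-{[(tert-butyldiphenylsilyl)oxy]methyl}-3-(3,4,5-trimethoxybenzyl)-5-(3,4,5-trimethoxyphenyl)tetrahydrofuran-2-ol
Conditions: i-Bu2AlH (1.1 equiv), CH2Cl2, −78 °C; aq. potassium sodium tartrate
Reagents that add atoms: none
Why: Partial reduction of a γ-lactone with one equivalent of i-Bu2AlH at low temperature stops at the lactol (anomer mixture, of no consequence) through the stable tetrahedral aluminate, and the non-basic conditions should leave the epimerisable C3 centre untouched if the crude lactol is used at once.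

Step 8
Reactants: 13 (3R,4R,5S)-4-{[(tert-butyldiphenylsilyl)oxy]methyl}-3-(3,4,5-trimethoxybenzyl)-5-(3,4,5-trimethoxyphenyl)tetrahydrofuran-2-ol
Product: 14 tert-butyl{[(2S,3R,4R)-4-(3,4,5-trimethoxybenzyl)-2-(3,4,5-trimethoxyphenyl)tetrahydrofuran-3-yl]methoxy}diphenylsilane
Conditions: Et3SiH (3 equiv), BF3·OEt2 (1.5 equiv), CH2Cl2, −78 °C; aq. NaHCO3
Reagents that add atoms: none
Why: Ionic hydrogenation of the lactol: BF3·OEt2 (returned in the net equation) ionises the anomeric C–O bond to the cyclic oxocarbenium ion, which Et3SiH reduces to the ring CH2 without creating a stereocentre, and at −78 °C this non-benzylic acetal position should ionise well before the benzylic C2–O bond.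

Step 9
Reactants: 14 tert-butyl{[(2S,3R,4R)-4-(3,4,5-trimethoxybenzyl)-2-(3,4,5-trimethoxyphenyl)tetrahydrofuran-3-yl]methoxy}diphenylsilane
Product: 15 [(2S,3R,4R)-4-(3,4,5-trimethoxybenzyl)-2-(3,4,5-trimethoxyphenyl)tetrahydrofuran-3-yl]methanol
Conditions: Bu4NF, THF, 0 °C → rt
Reagents that add atoms: none
Why: Fluoride-induced desilylation, driven by Si–F bond formation, frees the primary alcohol without touching the aryl methyl ethers or any ring stereocentre.

**Compound list**

1 | 3,4,5-trimethoxybenzaldehyde | COc1cc(C=O)cc(OC)c1OC | starting material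
2 | (2-carboxyethyl)triphenylphosphonium bromide | [Br-].OC(=O)CC[P+](c1ccccc1)(c1ccccc1)c1ccccc1 | starting material
3 | sodium 3-(triphenylphosphoranylidene)propanoate (carboxylate ylide, formed in situ) | [Na+].[O-]C(=O)CC=P(c1ccccc1)(c1ccccc1)c1ccccc1 | intermediate
4 | (E)-4-(3,4,5-trimethoxyphenyl)but-3-enoic acid | COc1cc(/C=C/CC(=O)O)cc(OC)c1OC | intermediate
5 | formaldehyde (used as paraformaldehyde) | C=O | starting material
6 | (4R,5S)-4-(hydroxymethyl)-5-(3,4,5-trimethoxyphenyl)dihydrofuran-2(3H)-one (trans) | O=C1O[C@H](c2cc(OC)c(OC)c(OC)c2)[C@@H](CO)C1 | intermediate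
7 | (4R,5S)-4-{[(tert-butyldiphenylsilyl)oxy]methyl}-5-(3,4,5-trimethoxyphenyl)dihydrofuran-2(3H)-one | O=C1O[C@H](c2cc(OC)c(OC)c(OC)c2)[C@@H](CO[Si](c2ccccc2)(c2ccccc2)C(C)(C)C)C1 | intermediate
8 | lithium (4R,5S)-4-{[(tert-butyldiphenylsilyl)oxy]methyl}-5-(3,4,5-trimethoxyphenyl)-4,5-dihydrofuran-2-olate (enolate of 7, formed in situ) | [Li+].[O-]C1=C[C@H](CO[Si](c2ccccc2)(c2ccccc2)C(C)(C)C)[C@@H](c2cc(OC)c(OC)c(OC)c2)O1 | intermediate
9 | (4R,5S)-4-{[(tert-butyldiphenylsilyl)oxy]methyl}-3-[hydroxy(3,4,5-trimethoxyphenyl)methyl]-5-(3,4,5-trimethoxyphenyl)dihydrofuran-2(3H)-one (diastereomer mixture at C3 and the carbinol carbon) | O=C1O[C@H](c2cc(OC)c(OC)c(OC)c2)[C@@H](CO[Si](c2ccccc2)(c2ccccc2)C(C)(C)C)C1C(O)c1cc(OC)c(OC)c(OC)c1 | intermediate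
10 | methanesulfonate of 9 (formed in situ, same diastereomer mixture) | O=C1O[C@H](c2cc(OC)c(OC)c(OC)c2)[C@@H](CO[Si](c2ccccc2)(c2ccccc2)C(C)(C)C)C1C(OS(C)(=O)=O)c1cc(OC)c(OC)c(OC)c1 | intermediate
11 | (3E,4R,5S)-4-{[(tert-butyldiphenylsilyl)oxy]methyl}-3-(3,4,5-trimethoxybenzylidene)-5-(3,4,5-trimethoxyphenyl)dihydrofuran-2(3H)-one | O=C1O[C@H](c2cc(OC)c(OC)c(OC)c2)[C@@H](CO[Si](c2ccccc2)(c2ccccc2)C(C)(C)C)/C1=C\c1cc(OC)c(OC)c(OC)c1 | intermediate
12 | (3R,4R,5S)-4-{[(tert-butyldiphenylsilyl)oxy]methyl}-3-(3,4,5-trimethoxybenzyl)-5-(3,4,5-trimethoxyphenyl)dihydrofuran-2(3H)-one (3,4-cis, 4,5-trans) | COc1cc(C[C@H]2C(=O)O[C@H](c3cc(OC)c(OC)c(OC)c3)[C@H]2CO[Si](c2ccccc2)(c2ccccc2)C(C)(C)C)cc(OC)c1OC | intermediate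
13 | (3R,4R,5S)-4-{[(tert-butyldiphenylsilyl)oxy]methyl}-3-(3,4,5-trimethoxybenzyl)-5-(3,4,5-trimethoxyphenyl)tetrahydrofuran-2-ol (anomer mixture) | COc1cc(C[C@H]2C(O)O[C@H](c3cc(OC)c(OC)c(OC)c3)[C@H]2CO[Si](c2ccccc2)(c2ccccc2)C(C)(C)C)cc(OC)c1OC | intermediate
14 | tert-butyl{[(2S,3R,4R)-4-(3,4,5-trimethoxybenzyl)-2-(3,4,5-trimethoxyphenyl)tetrahydrofuran-3-yl]methoxy}diphenylsilane | COc1cc(C[C@H]2CO[C@H](c3cc(OC)c(OC)c(OC)c3)[C@H]2CO[Si](c2ccccc2)(c2ccccc2)C(C)(C)C)cc(OC)c1OC | intermediate
15 | [(2S,3R,4R)-4-(3,4,5-trimethoxybenzyl)-2-(3,4,5-trimethoxyphenyl)tetrahydrofuran-3-yl]methanol | COc1cc(C[C@H]2CO[C@H](c3cc(OC)c(OC)c(OC)c3)[C@H]2CO)cc(OC)c1OC | target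

**Step count and risks**

Total steps: 9. Longest linear sequence: 9 steps (1 and 2 to 15).

Steps most likely to fail:

1. Step 2 (proposed method). The chiral ion pair may discriminate the alkene faces poorly, or the benzylic cation may be diverted to a second formaldehyde (dioxane or oligomer formation) or the arene may be hydroxymethylated. Fallback by known chemistry, setting out from aldehyde 1 and returning at 6: (S)-4-benzyloxazolidin-2-one is N-acylated with methyl 4-chloro-4-oxobutanoate (n-BuLi, THF, −78 °C) to methyl 4-[(4S)-4-benzyl-2-oxooxazolidin-3-yl]-4-oxobutanoate F1. Its dibutylboron enolate (Bu2BOTf, i-Pr2NEt, CH2Cl2, −78 → 0 °C) adds to 1 in an Evans syn-aldol reaction to give the syn adduct F2. The secondary hydroxyl of F2 closes onto the methyl ester (spontaneously or with a trace of acid) to the trans lactone imide F3; the syn aldol relationship translates into the trans ring relationship. LiOH/H2O2 removes the auxiliary to give (2S,3S)-5-oxo-2-(3,4,5-trimethoxyphenyl)tetrahydrofuran-3-carboxylic acid F4, and BH3·SMe2 reduces the free carboxyl group in the presence of the lactone to give 6.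

2. Step 6. Hydrogen delivery may be insufficiently face-selective because the C5 aryl group lies on the face that must be approached, or over-reduction may cleave the benzylic lactone C–O bond. Fallback, setting out from 7 and returning at 12, without hydrogenation: the lithium enolate 8 is alkylated with 3,4,5-trimethoxybenzyl bromide (THF, −78 °C), which should enter anti to the C4 substituent and give the all-trans lactone F5. F5 is deprotonated again (LiN(i-Pr)2, THF, −78 °C) to the lithium enolate F6, which is protonated under kinetic control by a hindered proton donor (2,6-di-tert-butyl-4-methylphenol) from the face opposite the silyloxymethyl group, giving the 3,4-cis lactone 12; recovered F5 can be recycled.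

3. Step 8. The Lewis acid may ionise the benzylic C2–O bond in competition with the lactol, leading to epimerisation at C2, reductive ring opening or Friedel–Crafts closure onto the trimethoxybenzyl ring. Fallback, setting out from 12 and returning at 14, without a Lewis acid: LiBH4 (THF) reduces the lactone to the diol (1S,2R,3R)-2-{[(tert-butyldiphenylsilyl)oxy]methyl}-3-(3,4,5-trimethoxybenzyl)-1-(3,4,5-trimethoxyphenyl)butane-1,4-diol F7. The primary hydroxyl is sulfonylated selectively (TsCl, pyridine, 0 °C) to the monotosylate F8, and the benzylic alkoxide (KOt-Bu, THF, 0 °C) displaces the primary tosylate in an intramolecular Williamson etherification (5-exo-tet) to give 14. The benzylic C–O bond is never broken, so C2 keeps its configuration.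

**Further compounds**

F1 | step 2 | methyl 4-[(4S)-4-benzyl-2-oxooxazolidin-3-yl]-4-oxobutanoate | COC(=O)CCC(=O)N1[C@@H](Cc2ccccc2)COC1=O
F2 | step 2 | methyl (3S)-4-[(4S)-4-benzyl-2-oxooxazolidin-3-yl]-3-[(S)-hydroxy(3,4,5-trimethoxyphenyl)methyl]-4-oxobutanoate | COC(=O)C[C@H](C(=O)N1[C@@H](Cc2ccccc2)COC1=O)[C@H](O)c1cc(OC)c(OC)c(OC)c1
F3 | step 2 | (4S)-4-benzyl-3-[(2S,3S)-5-oxo-2-(3,4,5-trimethoxyphenyl)tetrahydrofuran-3-carbonyl]oxazolidin-2-one | O=C1O[C@H](c2cc(OC)c(OC)c(OC)c2)[C@@H](C(=O)N2[C@@H](Cc3ccccc3)COC2=O)C1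
F4 | step 2 | (2S,3S)-5-oxo-2-(3,4,5-trimethoxyphenyl)tetrahydrofuran-3-carboxylic acid | O=C1O[C@H](c2cc(OC)c(OC)c(OC)c2)[C@@H](C(=O)O)C1
F5 | step 6 | (3S,4R,5S)-4-{[(tert-butyldiphenylsilyl)oxy]methyl}-3-(3,4,5-trimethoxybenzyl)-5-(3,4,5-trimethoxyphenyl)dihydrofuran-2(3H)-one | COc1cc(C[C@@H]2C(=O)O[C@H](c3cc(OC)c(OC)c(OC)c3)[C@H]2CO[Si](c2ccccc2)(c2ccccc2)C(C)(C)C)cc(OC)c1OC
F6 | step 6 | lithium (4R,5S)-4-{[(tert-butyldiphenylsilyl)oxy]methyl}-3-(3,4,5-trimethoxybenzyl)-5-(3,4,5-trimethoxyphenyl)-4,5-dihydrofuran-2-olate | [Li+].[O-]C1=C(Cc2cc(OC)c(OC)c(OC)c2)[C@H](CO[Si](c2ccccc2)(c2ccccc2)C(C)(C)C)[C@@H](c2cc(OC)c(OC)c(OC)c2)O1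
F7 | step 8 | (1S,2R,3R)-2-{[(tert-butyldiphenylsilyl)oxy]methyl}-3-(3,4,5-trimethoxybenzyl)-1-(3,4,5-trimethoxyphenyl)butane-1,4-diol | COc1cc(C[C@@H](CO)[C@H](CO[Si](c2ccccc2)(c2ccccc2)C(C)(C)C)[C@H](O)c2cc(OC)c(OC)c(OC)c2)cc(OC)c1OC
F8 | step 8 | (2R,3R,4S)-3-{[(tert-butyldiphenylsilyl)oxy]methyl}-4-hydroxy-2-(3,4,5-trimethoxybenzyl)-4-(3,4,5-trimethoxyphenyl)butyl 4-methylbenzenesulfonate | COc1cc(C[C@@H](COS(=O)(=O)c2ccc(C)cc2)[C@H](CO[Si](c2ccccc2)(c2ccccc2)C(C)(C)C)[C@H](O)c2cc(OC)c(OC)c(OC)c2)cc(OC)c1OC
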